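**Plan**
- Retrosynthesis: the silyl group is removed last. The C5–prenyl bond is cut back to an allyl ether on the C6 oxygen (Claisen rearrangement, then metathesis). Ring A is then cut at C1–C2 and C3–C4 in one operation.
- Enabling feature: in ring A the ester carbon C1 lies between the oxygenated carbons C2 and C6, and C4 carries the methyl group. C1–C6–C5–C4 therefore maps onto the C3-to-C6 diene of a 4-benzyloxy-6-methyl-2-pyrone-3-carboxylate, and C2–C3 onto an aryl ethynyl ether that takes the place of the lactone CO2.
- Forward: pyrone 6 is made in two steps from dimethyl malonate and the diketene–acetone adduct. Ring B is bought as 2,4-dimethoxyphenol and taken in five steps to ethynyl ether 16, whose two alkyne carbons come from trichloroethylene.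
- Ring A is the only ring built. It arises in step 8 by [4+2] cycloaddition and loss of CO2. Five further steps (debenzylation, O-allylation, Claisen rearrangement, cross-metathesis, desilylation) finish the target.
- Stereochemistry: the target has no stereocentre and its alkene carries two identical methyl groups, so only regiochemistry (cycloaddition, Claisen) has to be controlled.

Key step: step 8

Remark: ring A locants used in the text are C1 (ester-bearing), C2 (aryloxy), C3 (H), C4 (methyl), C5 (prenyl), C6 (OH), while compound names use IUPAC locants; every compound is achiral except the transient adduct 17, which is racemic.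

**Route**

Step 1
Reactants: 1 dimethyl malonate; 2 2,2,6-trimethyl-4H-1,3-dioxin-4-one
Product: 5 methyl 4-hydroxy-6-methyl-2-oxo-2H-pyran-3-carboxylate, via acetylketene 3 (not isolated), via dimethyl 2-(3-oxobutanoyl)malonate 4 (not isolated)
Conditions: NaH, DME, 0 °C; then 2, PhMe, 105 °C; 1 M HCl
Reagents that add atoms: none
Why: Thermal retro-[4+2] of the dioxinone releases acetylketene, which C-acylates the sodium enolate of 1, and the resulting 3,5-dioxo diester lactonizes through its enol oxygen onto one malonate ester (acetoacetylation of a malonate followed by pyrone closure, the dioxinone standing in for diketene).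

Step 2
Reactants: 5 methyl 4-hydroxy-6-methyl-2-oxo-2H-pyran-3-carboxylate
Product: 6 methyl 4-(benzyloxy)-6-methyl-2-oxo-2H-pyran-3-carboxylate
Conditions: BnOH, PPh3, DIAD, THF, 0 °C to rt
Reagents that add atoms: benzyl alcohol, OCc1ccccc1
Why: Mitsunobu O-alkylation, for which the strongly acidic vinylogous acid of 5 is a good pronucleophile; 4-hydroxy-2-pyrones are alkylated at O4 under these neutral conditions, which also spare the base-sensitive pyrone.

Step 3
Reactants: 7 2,4-dimethoxyphenol
Product: 8 2-hydroxy-3,5-dimethoxybenzaldehyde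
Conditions: MgCl2, Et3N, (CH2O)n, MeCN, reflux; aq. HCl
Reagents that add atoms: paraformaldehyde (as formaldehyde), C=O
Why: Casnati–Skattebøl ortho-formylation, in which the magnesium phenoxide delivers formaldehyde to the only free ortho carbon of 7 and a second formaldehyde accepts the hydride; the para and the other ortho position carry methoxy groups.

Step 4
Reactants: 8 2-hydroxy-3,5-dimethoxybenzaldehyde
Product: 9 2-(hydroxymethyl)-4,6-dimethoxyphenol
Conditions: NaBH4, MeOH/THF, 0 °C
Reagents that add atoms: none
Why: Borohydride reduction of an aryl aldehyde, with no other reducible group in 8.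

Step 5
Reactants: 9 2-(hydroxymethyl)-4,6-dimethoxyphenol
Product: 10 2-(tert-butyldimethylsilyloxymethyl)-4,6-dimethoxyphenol
Conditions: TBSCl (1.05 equiv), imidazole, CH2Cl2, 0 °C
Reagents that add atoms: tert-butyldimethylsilyl chloride, CC(C)(C)[Si](C)(C)Cl
Why: Chemoselective silylation, since the primary benzylic alcohol should react much faster than the phenol flanked by two ortho substituents, as is usual for salicyl alcohols.

Step 6
Reactants: 10 2-(tert-butyldimethylsilyloxymethyl)-4,6-dimethoxyphenol; 11 trichloroethylene
Product: 13 1-[(E)-1,2-dichlorovinyloxy]-2-(tert-butyldimethylsilyloxymethyl)-4,6-dimethoxybenzene, via dichloroacetylene 12 (not isolated)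
Conditions: K2CO3, DMF, 70 °C
Reagents that add atoms: none
Why: Elimination–addition (the standard first half of the trichloroethylene route to ynol ethers), in which base turns 11 into dichloroacetylene and the phenoxide adds to it in anti fashion; the phenoxide is the more stable anion, so the silyl group should stay on the benzylic oxygen.

Step 7
Reactants: 13 1-[(E)-1,2-dichlorovinyloxy]-2-(tert-butyldimethylsilyloxymethyl)-4,6-dimethoxybenzene
Product: 16 1-(ethynyloxy)-2-(tert-butyldimethylsilyloxymethyl)-4,6-dimethoxybenzene, via chloroethynyl aryl ether 14 (not isolated), via lithium aryloxyacetylide 15 (not isolated)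
Conditions: n-BuLi (2.3 equiv), THF, −78 to −40 °C; H2O, −78 °C; pentane extraction, used at once
Reagents that add atoms: none
Why: Dehydrochlorination to the chloroalkyne followed by lithium–chlorine exchange and cold protonation of the acetylide (the second half of the same ynol ether synthesis), giving a 2,6-disubstituted aryloxyacetylene that should be handleable if kept cold and acid-free.

Step 8
Reactants: 6 methyl 4-(benzyloxy)-6-methyl-2-oxo-2H-pyran-3-carboxylate; 16 1-(ethynyloxy)-2-(tert-butyldimethylsilyloxymethyl)-4,6-dimethoxybenzene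
Product: 18 methyl 2-(benzyloxy)-6-[2-(tert-butyldimethylsilyloxymethyl)-4,6-dimethoxyphenoxy]-4-methylbenzoate, via bicyclic lactone adduct 17 (not isolated)
Conditions: o-xylene, 140 °C, N2; 16 (2.5 equiv) added over 6 h; BHT (trace)
Reagents that add atoms: none
Why: Proposed new method: pyrone 6 is an electron-poor diene across its C3 and C6, and ynol ether 16 is nucleophilic at its terminal CH, so an asynchronous inverse-demand [4+2] should bond that CH to the methyl-bearing pyrone C6 (ring A C3–C4) and the oxygen-bearing alkyne carbon to the ester-bearing pyrone C3 (ring A C1–C2), the charge that builds up at C3 being held by its two carbonyl groups. The closest known reaction type is the cycloaddition of 3-carbomethoxy-2-pyrones with ketene acetals, and of 2-pyrones with ynamines, followed by extrusion of CO2 to give benzoates; a 4-alkoxy pyrone paired with an aryl ethynyl ether has not been shown. Ring A closes as the six-membered carbocycle of the 2-oxabicyclo[2.2.2]octadienone 17 by this intermolecular [4+2], and a retro-[4+2] loss of CO2 then aromatizes it directly, no elimination being needed because the 2π partner is already an alkyne. The two bridgehead centres of 17 vanish in that fragmentation, so no stereocentre has to be controlled. The step needs regioselectivity and site selectivity, and both rest on the polarization named above: the benzyloxy group makes pyrone C4 a poor acceptor and a poor leaving-group site, leaving C6 as the only electrophilic terminus for the alkyne CH. The same donor lowers the diene reactivity, which is met by 140 °C and slow addition of excess 16, an ether that has no β-hydrogen for retro-ene loss of a ketene.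

Step 9
Reactants: 18 methyl 2-(benzyloxy)-6-[2-(tert-butyldimethylsilyloxymethyl)-4,6-dimethoxyphenoxy]-4-methylbenzoate
Product: 19 methyl 2-[2-(tert-butyldimethylsilyloxymethyl)-4,6-dimethoxyphenoxy]-6-hydroxy-4-methylbenzoate
Conditions: H2 (1 atm), 10% Pd/C, EtOAc, rt
Reagents that add atoms: none
Why: Hydrogenolysis of the aryl benzyl ether, which in ethyl acetate should leave the benzylic silyl ether (its carbon is meta to both methoxy groups), the diaryl ether and the ester untouched.

Step 10
Reactants: 19 methyl 2-[2-(tert-butyldimethylsilyloxymethyl)-4,6-dimethoxyphenoxy]-6-hydroxy-4-methylbenzoate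
Product: 20 methyl 2-(allyloxy)-6-[2-(tert-butyldimethylsilyloxymethyl)-4,6-dimethoxyphenoxy]-4-methylbenzoate
Conditions: allyl bromide, K2CO3, DMF, 50 °C
Reagents that add atoms: allyl bromide, C=CCBr
Why: Williamson O-allylation of the salicylate phenol, with warm DMF overcoming its hydrogen bond to the ester.

Step 11
Reactants: 20 methyl 2-(allyloxy)-6-[2-(tert-butyldimethylsilyloxymethyl)-4,6-dimethoxyphenoxy]-4-methylbenzoate
Product: 21 methyl 3-allyl-6-[2-(tert-butyldimethylsilyloxymethyl)-4,6-dimethoxyphenoxy]-2-hydroxy-4-methylbenzoate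
Conditions: N,N-diethylaniline, 190 °C
Reagents that add atoms: none
Why: Aromatic Claisen rearrangement, in which only one of the two ortho carbons of the allyl ether (ring A C5) carries hydrogen, so the [3,3] shift and tautomerization should place the allyl group there, next to the C4 methyl.

Step 12
Reactants: 21 methyl 3-allyl-6-[2-(tert-butyldimethylsilyloxymethyl)-4,6-dimethoxyphenoxy]-2-hydroxy-4-methylbenzoate
Product: 22 methyl 6-[2-(tert-butyldimethylsilyloxymethyl)-4,6-dimethoxyphenoxy]-2-hydroxy-4-methyl-3-(3-methylbut-2-en-1-yl)benzoate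
Conditions: second-generation Grubbs catalyst RuCl2(H2IMes)(PCy3)(=CHPh) (5 mol %), 2-methyl-2-butene/CH2Cl2, 40 °C
Reagents that add atoms: 2-methyl-2-butene, CC=C(C)C
Why: Olefin cross-metathesis of the terminal allyl group with a large excess of 2-methyl-2-butene, a standard conversion of an ortho-allyl phenol into an ortho-prenyl phenol with loss of propene.

Step 13
Reactants: 22 methyl 6-[2-(tert-butyldimethylsilyloxymethyl)-4,6-dimethoxyphenoxy]-2-hydroxy-4-methyl-3-(3-methylbut-2-en-1-yl)benzoate
Product: 23 methyl 2-hydroxy-6-[2-(hydroxymethyl)-4,6-dimethoxyphenoxy]-4-methyl-3-(3-methylbut-2-en-1-yl)benzoate (CNP0583011.0)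
Conditions: TBAF, AcOH, THF, 0 °C to rt
Reagents that add atoms: none
Why: Fluoride-mediated cleavage of the primary silyl ether, buffered with acetic acid so that neither the ortho-prenyl phenol nor the ester meets strong base or acid.

**Compound list**
1 | dimethyl malonate | COC(=O)CC(=O)OC | starting material
2 | 2,2,6-trimethyl-4H-1,3-dioxin-4-one | CC1=CC(=O)OC(C)(C)O1 | starting material
3 | acetylketene (but-1-ene-1,3-dione), not isolated | CC(=O)C=C=O | intermediate
4 | dimethyl 2-(3-oxobutanoyl)malonate, not isolated | COC(=O)C(C(=O)OC)C(=O)CC(C)=O | intermediate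
5 | methyl 4-hydroxy-6-methyl-2-oxo-2H-pyran-3-carboxylate | COC(=O)C1=C(O)C=C(C)OC1=O | intermediate
6 | methyl 4-(benzyloxy)-6-methyl-2-oxo-2H-pyran-3-carboxylate | COC(=O)C1=C(OCc2ccccc2)C=C(C)OC1=O | intermediate
7 | 2,4-dimethoxyphenol | COc1ccc(O)c(OC)c1 | starting material
8 | 2-hydroxy-3,5-dimethoxybenzaldehyde | COc1cc(C=O)c(O)c(OC)c1 | intermediate
9 | 2-(hydroxymethyl)-4,6-dimethoxyphenol | COc1cc(CO)c(O)c(OC)c1 | intermediate
10 | 2-(tert-butyldimethylsilyloxymethyl)-4,6-dimethoxyphenol | COc1cc(CO[Si](C)(C)C(C)(C)C)c(O)c(OC)c1 | intermediate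
11 | trichloroethylene | ClC=C(Cl)Cl | starting material
12 | dichloroacetylene, not isolated | ClC#CCl | intermediate
13 | 1-[(E)-1,2-dichlorovinyloxy]-2-(tert-butyldimethylsilyloxymethyl)-4,6-dimethoxybenzene | Cl/C=C(Cl)\Oc1c(CO[Si](C)(C)C(C)(C)C)cc(OC)cc1OC | intermediate
14 | 1-(chloroethynyloxy)-2-(tert-butyldimethylsilyloxymethyl)-4,6-dimethoxybenzene, not isolated | ClC#COc1c(CO[Si](C)(C)C(C)(C)C)cc(OC)cc1OC | intermediate
15 | lithium [2-(tert-butyldimethylsilyloxymethyl)-4,6-dimethoxyphenoxy]acetylide, not isolated | [Li]C#COc1c(CO[Si](C)(C)C(C)(C)C)cc(OC)cc1OC | intermediate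
16 | 1-(ethynyloxy)-2-(tert-butyldimethylsilyloxymethyl)-4,6-dimethoxybenzene | C#COc1c(CO[Si](C)(C)C(C)(C)C)cc(OC)cc1OC | intermediate
17 | methyl 5-(benzyloxy)-8-[2-(tert-butyldimethylsilyloxymethyl)-4,6-dimethoxyphenoxy]-1-methyl-3-oxo-2-oxabicyclo[2.2.2]octa-5,7-diene-4-carboxylate, racemic, not isolated | COC(=O)C12C(=O)OC(C)(C=C1OCc1ccccc1)C=C2Oc1c(CO[Si](C)(C)C(C)(C)C)cc(OC)cc1OC | intermediate
18 | methyl 2-(benzyloxy)-6-[2-(tert-butyldimethylsilyloxymethyl)-4,6-dimethoxyphenoxy]-4-methylbenzoate | COC(=O)c1c(Oc2c(CO[Si](C)(C)C(C)(C)C)cc(OC)cc2OC)cc(C)cc1OCc1ccccc1 | intermediate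
19 | methyl 2-[2-(tert-butyldimethylsilyloxymethyl)-4,6-dimethoxyphenoxy]-6-hydroxy-4-methylbenzoate | COC(=O)c1c(Oc2c(CO[Si](C)(C)C(C)(C)C)cc(OC)cc2OC)cc(C)cc1O | intermediate
20 | methyl 2-(allyloxy)-6-[2-(tert-butyldimethylsilyloxymethyl)-4,6-dimethoxyphenoxy]-4-methylbenzoate | COC(=O)c1c(Oc2c(CO[Si](C)(C)C(C)(C)C)cc(OC)cc2OC)cc(C)cc1OCC=C | intermediate
21 | methyl 3-allyl-6-[2-(tert-butyldimethylsilyloxymethyl)-4,6-dimethoxyphenoxy]-2-hydroxy-4-methylbenzoate | COC(=O)c1c(Oc2c(CO[Si](C)(C)C(C)(C)C)cc(OC)cc2OC)cc(C)c(CC=C)c1O | intermediate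
22 | methyl 6-[2-(tert-butyldimethylsilyloxymethyl)-4,6-dimethoxyphenoxy]-2-hydroxy-4-methyl-3-(3-methylbut-2-en-1-yl)benzoate | COC(=O)c1c(Oc2c(CO[Si](C)(C)C(C)(C)C)cc(OC)cc2OC)cc(C)c(CC=C(C)C)c1O | intermediate
23 | methyl 2-hydroxy-6-[2-(hydroxymethyl)-4,6-dimethoxyphenoxy]-4-methyl-3-(3-methylbut-2-en-1-yl)benzoate (CNP0583011.0) | COC(=O)c1c(Oc2c(CO)cc(OC)cc2OC)cc(C)c(CC=C(C)C)c1O | target

**Step count and risks**

Total step count: 13. Longest linear sequence: 11 steps (7 to 23 through steps 3–13); the pyrone branch (steps 1–2) joins at step 8.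

Steps most likely to fail:

1. Step 8 (the untested cycloaddition).
 - What may go wrong: the donor-substituted pyrone may react more slowly than the terminal ynol ether oligomerizes at 140 °C, or the alkyne may add in conjugate fashion without ring closure.
 - Fallback (known chemistry): the diaryl ether C–O bond is made by cross-coupling instead of building ring A. It sets out from phenol 10. Commercial methyl 2,6-dihydroxy-4-methylbenzoate is mono-benzylated (BnBr, K2CO3, acetone; the second hydroxyl stays hydrogen-bonded to the ester) to methyl 2-(benzyloxy)-6-hydroxy-4-methylbenzoate F1. Tf2O and pyridine then give methyl 2-(benzyloxy)-4-methyl-6-(trifluoromethylsulfonyloxy)benzoate F2. Palladium-catalysed C–O coupling of F2 with 10 (Pd(OAc)2, 2-di-tert-butylphosphino-2′,4′,6′-triisopropylbiphenyl, K3PO4, toluene, 100 °C; a Buchwald–Hartwig-type diaryl ether synthesis in which the ortho ester favours reductive elimination) should give 18, where the route is rejoined.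

2. Step 7.
 - What may go wrong: the terminal ynol ether may be lost during aqueous quench and concentration, by hydration to the aryl acetate or by oligomerization.
 - Fallback: starting again from 13, the lithium acetylide 15 is trapped with Me3SiCl instead of water to give {[2-(tert-butyldimethylsilyloxymethyl)-4,6-dimethoxyphenoxy]ethynyl}trimethylsilane F3, which should survive chromatography and storage. Just before the cycloaddition the C–Si bond is cleaved with K2CO3 in MeOH at 0 °C, which leaves the alkyl O–Si bond alone. The ynol ether is extracted into pentane and transferred into o-xylene without being taken to dryness, which returns to the route at 16.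

3. Step 2.
 - What may go wrong: the ambident pyronate may be alkylated at the lactone carbonyl oxygen, giving the 2-benzyloxy-4-pyranone isomer, or the chelated enol may react sluggishly.
 - Fallback: the bond from C4 oxygen to benzyl is made by addition–elimination instead of alkylation. From 5, TsCl and Et3N in CH2Cl2 give methyl 6-methyl-2-oxo-4-(tosyloxy)-2H-pyran-3-carboxylate F4 (sulfonylation of 4-hydroxy-2-pyrones occurs at O4). Benzyl alcohol with K2CO3 in MeCN at 0 °C to rt then displaces the sulfonate at the doubly activated C4 (nucleophilic vinylic substitution) and returns to the route at 6.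

Further compounds
F1 | step 8 | methyl 2-(benzyloxy)-6-hydroxy-4-methylbenzoate | COC(=O)c1c(O)cc(C)cc1OCc1ccccc1
F2 | step 8 | methyl 2-(benzyloxy)-4-methyl-6-(trifluoromethylsulfonyloxy)benzoate | COC(=O)c1c(OS(=O)(=O)C(F)(F)F)cc(C)cc1OCc1ccccc1
F3 | step 7 | {[2-(tert-butyldimethylsilyloxymethyl)-4,6-dimethoxyphenoxy]ethynyl}trimethylsilane | C[Si](C)(C)C#COc1c(CO[Si](C)(C)C(C)(C)C)cc(OC)cc1OC
F4 | step 2 | methyl 6-methyl-2-oxo-4-(tosyloxy)-2H-pyran-3-carboxylate | COC(=O)C1=C(OS(=O)(=O)c2ccc(C)cc2)C=C(C)OC1=O
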